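A direct plan would take the ring from an arene (acid numbering: C1 CO2H, C2 OH, C3 CH3, C4 C=O, C5 quaternary, C6 CH3). Atraric acid A1 would be formylated at C5 and hydrogenolysed to methyl 3,5-dimethylorsellinate A2. The phenolate of A2 would be C5-farnesylated under a chiral phase-transfer catalyst to dienone ester A3, and A3 would be demethylated.
Its weakest steps would be:
- the enantioselective dearomative farnesylation, because the ambident phenolate could react at O, C3 or C5, and a loose ion pair would have to distinguish the faces of a flat, fully substituted ring without close analogy;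
- the closing thiolate demethylation, because the doubly flanked ester would need a forcing soft nucleophile that could also add to the dienone, next to an acid that decarboxylates easily;
- the formylation/hydrogenolysis pair, which would spend two steps on one methyl group and add no complexity.

The cyclohexadienone ring is not taken from an arene but assembled around the finished stereocentre. Cutting C3–C4 and C1=C6 gives a 3-oxopentanoate 1,3-dianion (C1–C3, carrying carboxyl and 3-methyl) and an acyclic 2,2-disubstituted β-keto aldehyde (C4–C6). The feature exploited is quaternary C5 flanked by C4=O and C6–CH3: it makes C4/C6 a graded 1,3-dielectrophile and stops a [3+3] salicylate annulation before aromaticity. One operation forms both bonds and the hexasubstituted ring. C5 is set beforehand by chelate-controlled double alkylation of (S)-3-hydroxybutanoate, all methyl groups arrive with the fragments, and the ester is chosen fluoride-labile, so no ambident phenolate, methyl installation or thiolate dealkylation remains.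

Key step: step 6

Convention: "farnesyl" = (2E,6E)-3,7,11-trimethyldodeca-2,6,10-trien-1-yl; ring atoms keep the acid numbering given above; keto/enol tautomers count as one compound.
Assumption: the second alkylation of the chelated dianion follows the facial rule of the first (entry anti to the carbinol methyl). This gives 2R in 7, which is 5R in the target. The descriptor changes in 8, 9, 14 and 15 come only from changed CIP priorities.

Step 1
Reactants: 1 ethyl (S)-3-hydroxybutanoate; 2 (2E,6E)-farnesyl bromide
Product: 4 ethyl (2S,3S)-2-farnesyl-3-hydroxybutanoate, via dilithium alkoxide–(Z)-enolate 3 (not isolated)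
Conditions: LDA (commercial solution, 2.2 equiv), THF, −78 → −20 °C; 2, DMPU, −78 → 0 °C; AcOH quench
Reagents that add atoms: (2E,6E)-farnesyl bromide 2, CC(C)=CCC/C(C)=C/CC/C(C)=C/CBr
Why: Fráter–Seebach alkylation, in which the six-membered lithium chelate 3 takes the allylic bromide by SN2 at its CH2 terminus (E,E geometry kept) anti to the carbinol methyl; the new C2 centre is erased again in step 2, so its selectivity is not critical.

Step 2
Reactants: 4 ethyl (2S,3S)-2-farnesyl-3-hydroxybutanoate; 5 iodomethane
Product: 7 ethyl (2R,3S)-2-farnesyl-3-hydroxy-2-methylbutanoate, via dilithium alkoxide–enolate 6 (not isolated)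
Conditions: LDA (2.5 equiv), THF, −78 → −10 °C; MeI (excess), DMPU, −78 → 0 °C; AcOH quench
Reagents that add atoms: iodomethane 5, CI
Why: second Fráter–Seebach alkylation, in which chelation fixes the geometry of the tetrasubstituted enolate 6 and MeI should again enter anti to the carbinol methyl, moving farnesyl to the other face and setting the quaternary centre (future C5) through the C–CH3 bond.

Step 3
Reactants: 7 ethyl (2R,3S)-2-farnesyl-3-hydroxy-2-methylbutanoate
Product: 8 (2S,3S)-2-farnesyl-2-methylbutane-1,3-diol
Conditions: LiAlH4, Et2O, 0 → 25 °C; careful H2O quench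
Reagents that add atoms: none
Why: hydride reduction of an ester, to which isolated trisubstituted alkenes are inert and in which the quaternary centre cannot epimerise.

Step 4
Reactants: 8 (2S,3S)-2-farnesyl-2-methylbutane-1,3-diol
Product: 9 (S)-2-farnesyl-2-methyl-3-oxobutanal
Conditions: Dess–Martin periodinane (2.5 equiv), pyridine, CH2Cl2, 0 → 25 °C; used directly
Reagents that add atoms: none
Why: buffered, non-nucleophilic Dess–Martin oxidation of both carbinols, which deliberately destroys the relay stereocentre, while the α-carbon bears no hydrogen, so the β-keto aldehyde can neither enolise nor racemise.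

Step 5
Reactants: 10 methyl 3-oxopentanoate; 11 2-(trimethylsilyl)ethanol
Product: 12 2-(trimethylsilyl)ethyl 3-oxopentanoate
Conditions: DMAP (cat.), toluene, reflux, MeOH distilled off
Reagents that add atoms: 2-(trimethylsilyl)ethanol 11, C[Si](C)(C)CCO
Why: DMAP-catalysed transesterification of a β-keto ester, driven by removal of methanol, which installs the fluoride-labile ester before the ring exists.

Step 6
Reactants: 9 (S)-2-farnesyl-2-methyl-3-oxobutanal; 12 2-(trimethylsilyl)ethyl 3-oxopentanoate
Product: 16 2-(trimethylsilyl)ethyl (5R)-5-farnesyl-4-hydroxy-3,5,6-trimethyl-2-oxocyclohex-1(6)-ene-1-carboxylate (C3/C4 epimer mixture), via sodium lithium 1,3-dianion 13 (not isolated), via open-chain aldol adduct 14 (not isolated), via cyclic aldol 15 (not isolated)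
Conditions: 12 (1.3 equiv), NaH then n-BuLi, THF, 0 °C; 9, −78 °C; AcOH, −78 °C; then piperidine/AcOH (20 mol% each), 4 Å MS, toluene, 25–40 °C
Reagents that add atoms: 2-(trimethylsilyl)ethyl 3-oxopentanoate 12, CCC(=O)CC(=O)OCC[Si](C)(C)C
Why: The γ-carbon of dianion 13 (future C3), its more basic and more nucleophilic terminus, adds to the aldehyde of 9, the more electrophilic of its two carbonyl groups (β-keto ester dianion aldol), and acetic acid frees 14, in which only the doubly activated C1–H2 is acidic enough to be enolised by piperidinium acetate. C1 then closes onto the methyl ketone carbon C6 in a 6-(enolendo)-exo-trig aldol to 15, and E1cB loss of water through the acidic C1–H gives the tetrasubstituted C1=C6 bond (intramolecular Knoevenagel condensation). The closest known reaction type is the [3+3] salicylate annulation of β-keto ester dianion equivalents with β-keto aldehyde equivalents, which shows the same pairing (γ-carbon with aldehyde carbon, α-carbon with ketone carbon) and tolerates acetyl groups on a quaternary carbon; here quaternary C5 forbids aromatisation, so the sequence should halt at the cyclohexenone. C5 is not touched and has no α-hydrogen, so it cannot epimerise, and the new centres C3 and C4 (and the transient ones in 15) are left uncontrolled because step 7 turns them into sp2 carbons. The selectivity needed is site pairing of two nucleophilic with two electrophilic positions, secured by the matched reactivity gradients of both partners, and closing the ring while C4 is still a carbinol keeps 4-hydroxy-2-pyrone formation, the usual trap of 3,5-dioxo esters, out of reach. Low temperature in the aldol stage and near-neutral closure are meant to suppress retro-aldol cleavage and β-elimination of the C4 hydroxyl.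

Step 7
Reactants: 16 2-(trimethylsilyl)ethyl (5R)-5-farnesyl-4-hydroxy-3,5,6-trimethyl-2-oxocyclohex-1(6)-ene-1-carboxylate
Product: 17 2-(trimethylsilyl)ethyl (5R)-5-farnesyl-2-hydroxy-3,5,6-trimethyl-4-oxocyclohexa-1(6),2-diene-1-carboxylate
Conditions: IBX (2 equiv), DMSO, 25 °C
Reagents that add atoms: none
Why: IBX oxidation of a β-hydroxy ketone to the β-diketone, which should rest as the hydrogen-bonded enol, so that C3 and C4 become sp2 and all epimers of 16 converge on one compound.

Step 8
Reactants: 17 2-(trimethylsilyl)ethyl (5R)-5-farnesyl-2-hydroxy-3,5,6-trimethyl-4-oxocyclohexa-1(6),2-diene-1-carboxylate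
Product: 19 (5R)-5-farnesyl-2-hydroxy-3,5,6-trimethyl-4-oxocyclohexa-1(6),2-diene-1-carboxylic acid (target), via tetrabutylammonium carboxylate 18 (not isolated)
Conditions: TBAF (3 equiv), THF, 0 → 25 °C; cold 0.5 M HCl to pH 3, extraction at 0 °C
Reagents that add atoms: none
Why: fluoride-induced fragmentation of a 2-(trimethylsilyl)ethyl ester (attack at silicon, loss of ethene), which acts far from the hindered acyl carbon, brings no carbon-philic nucleophile near the dienone (present as its enolate), and ends with a cold, mild acidification that should avoid decarboxylation and protonation of the polyene.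

Compound list
1 | ethyl (S)-3-hydroxybutanoate | C[C@H](O)CC(=O)OCC | starting material
2 | (2E,6E)-farnesyl bromide | CC(C)=CCC/C(C)=C/CC/C(C)=C/CBr | starting material
3 | dilithium alkoxide–(Z)-enolate of 1 | [Li+].[Li+].CCO/C([O-])=C/[C@H](C)[O-] | intermediate
4 | ethyl (2S,3S)-2-farnesyl-3-hydroxybutanoate | CCOC(=O)[C@@H](C/C=C(\C)CC/C=C(\C)CCC=C(C)C)[C@H](C)O | intermediate
5 | iodomethane | CI | starting material
6 | dilithium alkoxide–enolate of 4 | [Li+].[Li+].CCO/C([O-])=C(\C/C=C(\C)CC/C=C(\C)CCC=C(C)C)[C@H](C)[O-] | intermediate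
7 | ethyl (2R,3S)-2-farnesyl-3-hydroxy-2-methylbutanoate | CCOC(=O)[C@](C)(C/C=C(\C)CC/C=C(\C)CCC=C(C)C)[C@H](C)O | intermediate
8 | (2S,3S)-2-farnesyl-2-methylbutane-1,3-diol | OC[C@](C)(C/C=C(\C)CC/C=C(\C)CCC=C(C)C)[C@H](C)O | intermediate
9 | (S)-2-farnesyl-2-methyl-3-oxobutanal | O=C[C@](C)(C/C=C(\C)CC/C=C(\C)CCC=C(C)C)C(C)=O | intermediate
10 | methyl 3-oxopentanoate | CCC(=O)CC(=O)OC | starting material
11 | 2-(trimethylsilyl)ethanol | C[Si](C)(C)CCO | starting material
12 | 2-(trimethylsilyl)ethyl 3-oxopentanoate | CCC(=O)CC(=O)OCC[Si](C)(C)C | intermediate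
13 | sodium lithium 1,3-dianion of 12 | [Na+].[Li+].CC=C([O-])C=C([O-])OCC[Si](C)(C)C | intermediate
14 | 2-(trimethylsilyl)ethyl (6S)-6-farnesyl-5-hydroxy-4,6-dimethyl-3,7-dioxooctanoate (C4/C5 epimers; octanoate C2–C7 = ring C1–C6) | C[Si](C)(C)CCOC(=O)CC(=O)C(C)C(O)[C@](C)(C/C=C(\C)CC/C=C(\C)CCC=C(C)C)C(C)=O | intermediate
15 | 2-(trimethylsilyl)ethyl (5S)-5-farnesyl-4,6-dihydroxy-3,5,6-trimethyl-2-oxocyclohexane-1-carboxylate (epimer mixture) | CC(C)=CCC/C(C)=C/CC/C(C)=C/C[C@@]1(C)C(O)C(C)C(=O)C(C(=O)OCC[Si](C)(C)C)C1(C)O | intermediate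
16 | 2-(trimethylsilyl)ethyl (5R)-5-farnesyl-4-hydroxy-3,5,6-trimethyl-2-oxocyclohex-1(6)-ene-1-carboxylate (C3/C4 epimers) | CC(C)=CCC/C(C)=C/CC/C(C)=C/C[C@@]1(C)C(O)C(C)C(=O)C(C(=O)OCC[Si](C)(C)C)=C1C | intermediate
17 | 2-(trimethylsilyl)ethyl (5R)-5-farnesyl-2-hydroxy-3,5,6-trimethyl-4-oxocyclohexa-1(6),2-diene-1-carboxylate | CC(C)=CCC/C(C)=C/CC/C(C)=C/C[C@@]1(C)C(=O)C(C)=C(O)C(C(=O)OCC[Si](C)(C)C)=C1C | intermediate
18 | tetrabutylammonium salt of 19 | CCCC[N+](CCCC)(CCCC)CCCC.CC(C)=CCC/C(C)=C/CC/C(C)=C/C[C@@]1(C)C(=O)C(C)=C(O)C(C(=O)[O-])=C1C | intermediate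
19 | (5R)-5-farnesyl-2-hydroxy-3,5,6-trimethyl-4-oxocyclohexa-1(6),2-diene-1-carboxylic acid | CC(C)=CCC/C(C)=C/CC/C(C)=C/C[C@@]1(C)C(=O)C(C)=C(O)C(C(=O)O)=C1C | target

Total steps: 8. Longest linear sequence: 7 (steps 1–4 and 6–8, from 1).

Steps most likely to fail

Step 6. The strongly basic aldol stage may fragment the aldolate (retro-aldol, loss of the formyl carbon). The amine-catalysed closure may be slow at the hindered ketone or be accompanied by β-elimination of the C4 hydroxyl. The fallback changes from the anionic to the Lewis-acid manifold and sets out from 12. Compound 12 would be silylated (Me3SiCl, Et3N) to 2-(trimethylsilyl)ethyl 3-(trimethylsilyloxy)pent-2-enoate F1, and then (LDA; Me3SiCl) to 1-[2-(trimethylsilyl)ethoxy]-1,3-bis(trimethylsilyloxy)penta-1,3-diene F2. F2 and 9 with TiCl4 in CH2Cl2 at −78 °C would undergo a Mukaiyama aldol at the aldehyde through the terminal diene carbon. The remaining silyl enol ether would then close onto the titanium-activated ketone, with the C4 oxygen held as a titanium alkoxide and no base present. The fallback comes back at 16.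

Step 2. Re-enolisation of the α-branched ester may stay incomplete, and the facial bias of the chelate may erode at a tetrasubstituted enolate. The fallback sets the centre by an auxiliary-controlled farnesylation instead of a relay-controlled methylation and sets out from 2.
- Commercial ethyl 2-methyl-3-oxobutanoate and L-valine tert-butyl ester would be condensed to the hydrogen-bonded enamino ester ethyl (Z)-3-{[(2S)-1-tert-butoxy-3-methyl-1-oxobutan-2-yl]amino}-2-methylbut-2-enoate F3.
- Its lithio derivative (LDA, toluene) would be alkylated with 2 to the ketimine F4. The external ligand (HMPA or THF), whose choice switches the attacked face, would be selected for the R series.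
- Mild aqueous acid would give ethyl (R)-2-farnesyl-2-methyl-3-oxobutanoate F5.
- LiAlH4 would give (2S,3RS)-2-farnesyl-2-methylbutane-1,3-diol F6, and Dess–Martin oxidation would give 9, where the fallback comes back.

Step 7. The carbinol lies between a quaternary and a tertiary carbon, so oxidation may be slow and give way to β-elimination of water or to over-oxidation at C3. The fallback brings C4 in at the carboxyl level, so that the ring never holds a C4 carbinol, and sets out from 7.
- Saponification (LiOH, aq. THF/MeOH) would give (2R,3S)-2-farnesyl-3-hydroxy-2-methylbutanoic acid F7.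
- Carboxyl activation (PhSO2Cl, pyridine, retention at the carbinol carbon) would give (3R,4S)-3-farnesyl-3,4-dimethyloxetan-2-one F8.
- Acyl–oxygen opening of the strained lactone by the γ-carbon of dianion 13 would give 2-(trimethylsilyl)ethyl (6R,7S)-6-farnesyl-7-hydroxy-4,6-dimethyl-3,5-dioxooctanoate F9.
- IBX oxidation of the methyl carbinol, where no β-elimination is possible across the quaternary carbon, would give 2-(trimethylsilyl)ethyl (R)-6-farnesyl-4,6-dimethyl-3,5,7-trioxooctanoate F10.
- Et3N would close F10 in the same Knoevenagel mode, now driven by formation of the vinylogous acid anion. The fallback comes back at 17.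

Further compounds
F1 | step 6 | 2-(trimethylsilyl)ethyl 3-(trimethylsilyloxy)pent-2-enoate | CCC(O[Si](C)(C)C)=CC(=O)OCC[Si](C)(C)C
F2 | step 6 | 1-[2-(trimethylsilyl)ethoxy]-1,3-bis(trimethylsilyloxy)penta-1,3-diene | CC=C(O[Si](C)(C)C)C=C(O[Si](C)(C)C)OCC[Si](C)(C)C
F3 | step 2 | ethyl (Z)-3-{[(2S)-1-tert-butoxy-3-methyl-1-oxobutan-2-yl]amino}-2-methylbut-2-enoate | CCOC(=O)/C(C)=C(/C)N[C@@H](C(C)C)C(=O)OC(C)(C)C
F4 | step 2 | ethyl (2R)-3-{[(2S)-1-tert-butoxy-3-methyl-1-oxobutan-2-yl]imino}-2-farnesyl-2-methylbutanoate | CCOC(=O)[C@](C)(C/C=C(\C)CC/C=C(\C)CCC=C(C)C)C(C)=N[C@@H](C(C)C)C(=O)OC(C)(C)C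
F5 | step 2 | ethyl (R)-2-farnesyl-2-methyl-3-oxobutanoate | CCOC(=O)[C@](C)(C/C=C(\C)CC/C=C(\C)CCC=C(C)C)C(C)=O
F6 | step 2 | (2S,3RS)-2-farnesyl-2-methylbutane-1,3-diol | OC[C@](C)(C/C=C(\C)CC/C=C(\C)CCC=C(C)C)C(C)O
F7 | step 7 | (2R,3S)-2-farnesyl-3-hydroxy-2-methylbutanoic acid | OC(=O)[C@](C)(C/C=C(\C)CC/C=C(\C)CCC=C(C)C)[C@H](C)O
F8 | step 7 | (3R,4S)-3-farnesyl-3,4-dimethyloxetan-2-one | O=C1O[C@@H](C)[C@@]1(C)C/C=C(\C)CC/C=C(\C)CCC=C(C)C
F9 | step 7 | 2-(trimethylsilyl)ethyl (6R,7S)-6-farnesyl-7-hydroxy-4,6-dimethyl-3,5-dioxooctanoate | C[Si](C)(C)CCOC(=O)CC(=O)C(C)C(=O)[C@](C)(C/C=C(\C)CC/C=C(\C)CCC=C(C)C)[C@H](C)O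
F10 | step 7 | 2-(trimethylsilyl)ethyl (R)-6-farnesyl-4,6-dimethyl-3,5,7-trioxooctanoate | C[Si](C)(C)CCOC(=O)CC(=O)C(C)C(=O)[C@](C)(C/C=C(\C)CC/C=C(\C)CCC=C(C)C)C(C)=O
A1 | direct plan | atraric acid (methyl 2,4-dihydroxy-3,6-dimethylbenzoate) | COC(=O)c1c(C)cc(O)c(C)c1O
A2 | direct plan | methyl 2,4-dihydroxy-3,5,6-trimethylbenzoate (methyl 3,5-dimethylorsellinate) | COC(=O)c1c(C)c(C)c(O)c(C)c1O
A3 | direct plan | methyl (5R)-5-farnesyl-2-hydroxy-3,5,6-trimethyl-4-oxocyclohexa-1(6),2-diene-1-carboxylate | CC(C)=CCC/C(C)=C/CC/C(C)=C/C[C@@]1(C)C(=O)C(C)=C(O)C(C(=O)OC)=C1C
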